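**Plan**

1. Retrosynthesis: the lactone is cut at C3=C4 (metathesis) and O1–C2 (acylation). C4 and the C2′ oxygen are then re-joined into a temporary all-cis oxane (O, C2′, C1′, C6, C5, C4). The side chain is cut at C4′–O (reduction) and C5′–C6′ (aldol), the oxane at C4–C5 and C6–O (Prins cyclisation), and last C1′–C2′ (allylation).
2. Enabling feature: the lactone oxygen on C6 is 1,3-anti to the hydroxyl on C2′. This is the relation of an equatorial 4-oxygen to the ring oxygen in an all-cis 2,4,6-trisubstituted oxane. A halomethyl handle on C4 lets zinc expel the C2′ oxygen again.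
3. Forward order: C2′ carbinol, then the oxane ring (steps 4–7, carrying the acrylate from step 5), then chain extension at the ketone arm. The oxane is opened by zinc and the dihydropyranone ring is closed last.
4. Stereochemistry: C2′ comes from reagent-controlled allylboration. C6 is relayed from C2′ in the Prins chair. C6′ is relayed from the C2′ ring oxygen by a 1,5-anti boron aldol, and C4′ from C6′ by chelate-controlled syn reduction. The oxane center at C4 is temporary.

Key step: step 4

Remark on locants: the lactone ring is O1, C2(=O), C3, C4, C5, C6, and the chain on C6 is C1′–C15′ (hydroxyls on C2′, C4′, C6′). These locants are used for all intermediates.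

**Step 1**
Reactants: 1 ethyl 2-(2-methyl-1,3-dioxolan-2-yl)acetate
Product: 2 2-(2-methyl-1,3-dioxolan-2-yl)acetaldehyde
Conditions: iBu2AlH (1.05 equiv), CH2Cl2, −78 °C; MeOH, aq. potassium sodium tartrate
Reagents that add atoms: none
Why: Low-temperature half-reduction of an ester with a dialkylaluminium hydride; the tetrahedral aluminium hemiacetal, chelated by a ketal oxygen, should persist until work-up and limit over-reduction, and no stereocenter is formed.

**Step 2**
Reactants: 2 2-(2-methyl-1,3-dioxolan-2-yl)acetaldehyde; 3 allylmagnesium bromide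
Product: 4 (2R)-1-(2-methyl-1,3-dioxolan-2-yl)pent-4-en-2-ol
Conditions: (+)-Ipc2BOMe, 3, Et2O, 0 °C → rt; then 2, −78 °C; 3 M NaOH, 30% H2O2, rt
Reagents that add atoms: none
Why: Brown asymmetric allylboration: (+)-Ipc2B(allyl), formed in the flask, transfers the allyl group through a closed chair transition state, and with isopinocampheyl groups derived from (−)-α-pinene addition is expected on the Re face of the aldehyde, which sets the (R)-carbinol that becomes C2′.

**Step 3**
Reactants: 4 (2R)-1-(2-methyl-1,3-dioxolan-2-yl)pent-4-en-2-ol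
Product: 5 (4R)-4-hydroxyhept-6-en-2-one
Conditions: 1 M HCl, THF, 0 °C → rt
Reagents that add atoms: water, O
Why: Acid-catalysed hydrolysis of a dioxolane ketal; the β-hydroxy ketone should tolerate brief dilute acid at or below room temperature, and the carbinol center is not touched.

**Step 4**
Reactants: 5 (4R)-4-hydroxyhept-6-en-2-one; 6 2-bromo-1,1-diethoxyethane
Product: 8 1-[(2R,4R,6S)-6-(bromomethyl)-4-hydroxyoxan-2-yl]propan-2-one, via oxanyl trifluoroacetate 7 (not isolated)
Conditions: 6 (1.3 equiv), CF3CO2H (20 equiv), CH2Cl2, 0 °C → rt; evaporate; K2CO3, MeOH, 0 °C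
Reagents that add atoms: trifluoroacetic acid, OC(=O)C(F)(F)F
Why: Prins cyclisation: CF3CO2H exchanges an ethoxy group of 6 for the C2′ hydroxyl of 5 and ionises the mixed acetal to an (E)-oxocarbenium ion (O=C4), the terminal alkene carbon C5 adds to C4 and the secondary cation left at C6 is captured by trifluoroacetate, so that C4–C5 and C6–O are formed in one operation, and methanolysis then frees the C6 hydroxyl. The closest known reaction type is the acid-mediated Prins cyclisation of homoallylic alcohols with aldehydes or their acetals to 4-acyloxy oxanes. The oxane ring (O, C2′, C1′, C6, C5, C4) closes by 6-endo attack of the alkene on the oxocarbenium carbon through a chair transition state. In that chair the 2-oxopropyl group on C2′ and the bromomethyl group on C4 are equatorial and the carboxylate enters equatorially, so the existing C2′ center should control both new centers and give the all-cis oxane; C6 thus gets the configuration that is 1,3-anti to the C2′ oxygen, while the C4 center is temporary. The step needs the alkene, not the ketone (oxygen or enol), to be the nucleophile and needs ring closure to outrun 2-oxonia-Cope side-chain exchange: the electron-poor bromomethyl oxocarbenium should cyclise fast, acid-catalysed enolisation toward the methyl group is slow at 0 °C, and no free aldehyde or water is present.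

**Step 5**
Reactants: 8 1-[(2R,4R,6S)-6-(bromomethyl)-4-hydroxyoxan-2-yl]propan-2-one; 9 acryloyl chloride
Product: 10 (2S,4R,6R)-2-(bromomethyl)-6-(2-oxopropyl)oxan-4-yl prop-2-enoate
Conditions: 9, iPr2NEt, DMAP (cat.), CH2Cl2, −20 → 0 °C
Reagents that add atoms: none
Why: O-acylation of an unhindered equatorial secondary alcohol with an acid chloride; no stereocenter is affected, and the acrylate supplies O1–C2–C3 of the lactone.

**Step 6**
Reactants: 10 (2S,4R,6R)-2-(bromomethyl)-6-(2-oxopropyl)oxan-4-yl prop-2-enoate; 11 decanal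
Product: 12 (2S,4R,6R)-2-(bromomethyl)-6-[(4R)-4-hydroxy-2-oxotridecyl]oxan-4-yl prop-2-enoate
Conditions: Bu2BOTf, iPr2NEt, Et2O, −78 °C; 11, −78 → −20 °C; pH 7 buffer, MeOH
Reagents that add atoms: none
Why: Boron-mediated aldol addition of a methyl ketone with 1,5-anti induction: kinetic enolisation on the methyl side, then addition through a transition state organised by the β-oxygen (here the oxane oxygen on C2′) should place the C6′ hydroxyl anti to the C2′–O bond; a dialkylboron enolate at −78 °C is not expected to attack the acrylate or the alkyl bromide.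

**Step 7**
Reactants: 12 (2S,4R,6R)-2-(bromomethyl)-6-[(4R)-4-hydroxy-2-oxotridecyl]oxan-4-yl prop-2-enoate
Product: 13 (2S,4R,6S)-2-(bromomethyl)-6-[(2R,4R)-2,4-dihydroxytridecyl]oxan-4-yl prop-2-enoate
Conditions: Et2BOMe, NaBH4, THF/MeOH (4:1), −78 °C; MeOH co-evaporation
Reagents that add atoms: none
Why: Narasaka–Prasad reduction: the boron chelate of the β-hydroxy ketone is reduced by external hydride delivery, which should set C4′ syn to C6′ and therefore anti to C2′; at −78 °C borohydride should leave the acrylate and the bromide untouched.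

**Step 8**
Reactants: 13 (2S,4R,6S)-2-(bromomethyl)-6-[(2R,4R)-2,4-dihydroxytridecyl]oxan-4-yl prop-2-enoate
Product: 15 (4S,6S,8R,10R)-6,8,10-trihydroxynonadec-1-en-4-yl prop-2-enoate, via iodomethyl oxane 14 (not isolated)
Conditions: NaI, 2-butanone, 70 °C; then Zn dust (activated), THF/H2O (4:1), rt, sonication
Reagents that add atoms: none
Why: Finkelstein exchange followed by zinc-mediated reductive β-elimination of a β-halo ether (Boord/Bernet–Vasella fragmentation): zinc inserts into the C–I bond and expels the ring oxygen, which opens the temporary oxane, frees the C2′ hydroxyl and leaves C4 as a vinyl group; no stereocenter is touched, and near-neutral aqueous THF at room temperature is chosen to suppress acyl migration.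

**Step 9**
Reactants: 15 (4S,6S,8R,10R)-6,8,10-trihydroxynonadec-1-en-4-yl prop-2-enoate
Product: 16 (6S)-6-[(2S,4R,6R)-2,4,6-trihydroxypentadecyl]-5,6-dihydro-2H-pyran-2-one
Conditions: second-generation Grubbs catalyst (H2IMes)(PCy3)Cl2Ru=CHPh (5 mol %), CH2Cl2 (0.005 M), 40 °C
Reagents that add atoms: none
Why: Ring-closing metathesis of the acrylate of a homoallylic alcohol closes the six-membered unsaturated lactone at C3=C4, the ring size enforcing the cis alkene; free hydroxyls are tolerated and ethene is lost.

**Compound list**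

1 | ethyl 2-(2-methyl-1,3-dioxolan-2-yl)acetate | CCOC(=O)CC1(C)OCCO1 | starting material
2 | 2-(2-methyl-1,3-dioxolan-2-yl)acetaldehyde | CC1(CC=O)OCCO1 | intermediate
3 | allylmagnesium bromide | C=CC[Mg]Br | starting material
4 | (2R)-1-(2-methyl-1,3-dioxolan-2-yl)pent-4-en-2-ol | CC1(C[C@H](O)CC=C)OCCO1 | intermediate
5 | (4R)-4-hydroxyhept-6-en-2-one | CC(=O)C[C@H](O)CC=C | intermediate
6 | 2-bromo-1,1-diethoxyethane | CCOC(CBr)OCC | starting material
7 | (2S,4R,6R)-2-(bromomethyl)-6-(2-oxopropyl)oxan-4-yl 2,2,2-trifluoroacetate | CC(=O)C[C@H]1C[C@@H](OC(=O)C(F)(F)F)C[C@@H](CBr)O1 | intermediate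
8 | 1-[(2R,4R,6S)-6-(bromomethyl)-4-hydroxyoxan-2-yl]propan-2-one | CC(=O)C[C@H]1C[C@@H](O)C[C@@H](CBr)O1 | intermediate
9 | acryloyl chloride | C=CC(=O)Cl | starting material
10 | (2S,4R,6R)-2-(bromomethyl)-6-(2-oxopropyl)oxan-4-yl prop-2-enoate | CC(=O)C[C@H]1C[C@@H](OC(=O)C=C)C[C@@H](CBr)O1 | intermediate
11 | decanal | CCCCCCCCCC=O | starting material
12 | (2S,4R,6R)-2-(bromomethyl)-6-[(4R)-4-hydroxy-2-oxotridecyl]oxan-4-yl prop-2-enoate | CCCCCCCCC[C@@H](O)CC(=O)C[C@H]1C[C@@H](OC(=O)C=C)C[C@@H](CBr)O1 | intermediate
13 | (2S,4R,6S)-2-(bromomethyl)-6-[(2R,4R)-2,4-dihydroxytridecyl]oxan-4-yl prop-2-enoate | CCCCCCCCC[C@@H](O)C[C@@H](O)C[C@H]1C[C@@H](OC(=O)C=C)C[C@@H](CBr)O1 | intermediate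
14 | (2S,4R,6S)-6-[(2R,4R)-2,4-dihydroxytridecyl]-2-(iodomethyl)oxan-4-yl prop-2-enoate | CCCCCCCCC[C@@H](O)C[C@@H](O)C[C@H]1C[C@@H](OC(=O)C=C)C[C@@H](CI)O1 | intermediate
15 | (4S,6S,8R,10R)-6,8,10-trihydroxynonadec-1-en-4-yl prop-2-enoate | CCCCCCCCC[C@@H](O)C[C@@H](O)C[C@H](O)C[C@@H](OC(=O)C=C)CC=C | intermediate
16 | (6S)-6-[(2S,4R,6R)-2,4,6-trihydroxypentadecyl]-5,6-dihydro-2H-pyran-2-one | CCCCCCCCC[C@@H](O)C[C@@H](O)C[C@H](O)C[C@@H]1CC=CC(=O)O1 | target

**Step count**

Total steps: 9. Longest linear sequence: 9 steps (1 to 16).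

**Steps most likely to fail**

1. Step 4. The two side chains may be scrambled by 2-oxonia-Cope rearrangement followed by acetal exchange, which would give symmetric oxanes and erode enantiopurity. The β-hydroxy ketone may also dehydrate in acid before it is captured as the oxocarbenium ion. The fallback sets out from 5 and comes back at 8. It separates acetal formation from cyclisation. Compound 5 is treated with N-bromosuccinimide and ethyl vinyl ether (CH2Cl2, −40 → 0 °C) to give the mixed bromoacetal (4R)-4-(2-bromo-1-ethoxyethoxy)hept-6-en-2-one F1. This is ionised in a separate water-free operation (BF3·OEt2, AcOH, Me3SiOAc, hexane/CH2Cl2, 0 °C) to the all-cis oxanyl acetate F2. K2CO3 in MeOH then gives 8.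

2. Step 8. The acrylate may migrate from the C6 oxygen to the newly freed C2′ hydroxyl, or be solvolysed, under the influence of zinc alkoxide or hydroxide. Halide exchange next to the ring oxygen may also be slow. The fallback sets out from 8 and comes back at 16. It keeps every acyl group away from the ring opening.
   - Compound 8 is protected with 4-methoxybenzyl trichloroacetimidate and Sc(OTf)3 (cat.) as the C6 4-methoxybenzyl ether F3.
   - Aldol addition with 11 and syn reduction, as in steps 6 and 7, give the hydroxy ketone F4 and the diol F5.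
   - Zn in refluxing EtOH opens the oxane to the triol F6.
   - Bu(t)Me2SiOTf and 2,6-lutidine give the tris(silyl) ether F7, and DDQ frees the C6 hydroxyl in the alcohol F8.
   - Acylation with 9 gives the acrylate F9, and ring-closing metathesis gives the silylated lactone F10.
   - HF·pyridine then gives 16.

3. Step 6. The remote ring oxygen may give too little facial bias, or enolisation toward C3′ may be followed by β-elimination of the ring oxygen. The fallback sets out from 10 and comes back at 12. It replaces substrate control by reagent control: 10 is enolised with the antipode of Ipc2BCl whose own facial preference reinforces the 1,5-anti bias (Et3N, Et2O, −78 °C) and then treated with 11. No new compound arises (F0).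

**Further compounds**

F1 | step 4 | (4R)-4-(2-bromo-1-ethoxyethoxy)hept-6-en-2-one, mixed bromoacetal, both epimers at the acetal carbon | CC(=O)C[C@@H](CC=C)OC(CBr)OCC
F2 | step 4 | (2S,4R,6R)-2-(bromomethyl)-6-(2-oxopropyl)oxan-4-yl acetate | CC(=O)C[C@H]1C[C@@H](OC(C)=O)C[C@@H](CBr)O1
F0 | step 6 | none | none
F3 | step 8 | 4-methoxybenzyl ether of 8 at the C6 oxygen | CC(=O)C[C@H]1C[C@@H](OCc2ccc(OC)cc2)C[C@@H](CBr)O1
F4 | step 8 | aldol adduct of F3 with decanal (C6′ hydroxyl, C4′ ketone) | CCCCCCCCC[C@@H](O)CC(=O)C[C@H]1C[C@@H](OCc2ccc(OC)cc2)C[C@@H](CBr)O1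
F5 | step 8 | syn-4′,6′-diol from F4 | CCCCCCCCC[C@@H](O)C[C@@H](O)C[C@H]1C[C@@H](OCc2ccc(OC)cc2)C[C@@H](CBr)O1
F6 | step 8 | (4S,6S,8R,10R)-4-[(4-methoxyphenyl)methoxy]nonadec-1-ene-6,8,10-triol | CCCCCCCCC[C@@H](O)C[C@@H](O)C[C@H](O)C[C@@H](OCc1ccc(OC)cc1)CC=C
F7 | step 8 | tris(tert-butyldimethylsilyl) ether of F6 | CCCCCCCCC[C@@H](O[Si](C)(C)C(C)(C)C)C[C@@H](O[Si](C)(C)C(C)(C)C)C[C@H](O[Si](C)(C)C(C)(C)C)C[C@@H](OCc1ccc(OC)cc1)CC=C
F8 | step 8 | C6 alcohol from F7 after loss of the 4-methoxybenzyl group | CCCCCCCCC[C@@H](O[Si](C)(C)C(C)(C)C)C[C@@H](O[Si](C)(C)C(C)(C)C)C[C@H](O[Si](C)(C)C(C)(C)C)C[C@@H](O)CC=C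
F9 | step 8 | acrylate of F8 | CCCCCCCCC[C@@H](O[Si](C)(C)C(C)(C)C)C[C@@H](O[Si](C)(C)C(C)(C)C)C[C@H](O[Si](C)(C)C(C)(C)C)C[C@@H](OC(=O)C=C)CC=C
F10 | step 8 | 2′,4′,6′-tris(tert-butyldimethylsilyl) ether of 16 | CCCCCCCCC[C@@H](O[Si](C)(C)C(C)(C)C)C[C@@H](O[Si](C)(C)C(C)(C)C)C[C@H](O[Si](C)(C)C(C)(C)C)C[C@@H]1CC=CC(=O)O1
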